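**Retrosynthetic overview**

1. The target is a 2,5-dihydroxy-1,4-naphthoquinone (C1–C8a) with a 2,4-dihydroxy-6-methylbenzoyl group at C6 and, through a CH2 group at C7, a 4-hydroxy-2-pyranone (O1, C2=O, C3, C4–OH, C5, C6). The plan rests on this lactone ring: its O1–C6 bond is closed last, by gold catalysis, from a tert-butyl 3-oxohex-4-ynoate side chain.
2. Endgame after ring closure: O-acetate on the pyranone, CAN unmasking of the 1,4-quinone from a 1,2,4,5-tetramethoxynaphthalene, hydroxide exchange of C2–OMe (and of the acetate), then BCl3 removal of both benzyl ethers and the chelated C5 methyl ether.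
3. Side chain: C7–CH2CH2OTBS → arylacetaldehyde → terminal alkyne (Ohira–Bestmann) → methyl ynoate → crossed Claisen with tert-butyl acetate.
4. Core: the C5–C8 ring comes from a Michael–Dieckmann annulation (C7–C8 and C5–C6 bonds) of lithiated methyl 3,4,6-trimethoxy-2-methylbenzoate (from 2,4,5-trimethoxybenzaldehyde) with an aryl ynone (from 2,4-dihydroxy-6-methylbenzaldehyde and 3-butyn-1-ol).
5. Ring order: second naphthalene ring (step 8) → pyranone (step 15) → quinone revealed (step 17).

Key step: step 15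

Remark: the target has no stereocentre and no defined axis, so no enantiocontrol is needed; the stereogenic intermediates 2–4, 13 and 16 are racemic and lose that element in the same or the next step. Naphthalene locants C1–C8a follow the numbering of the final naphthoquinone throughout.

**Route**

Step 1
Reactants: 1 2,4,5-trimethoxybenzaldehyde
Product: 5 3,4,6-trimethoxy-2-methylbenzaldehyde, via lithium α-amino alkoxide 2 (not isolated), via ring-lithiated α-amino alkoxide 3 (not isolated), via methylated α-amino alkoxide 4 (not isolated)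
Conditions: Me2NCH2CH2N(Me)Li (from Me2NCH2CH2NHMe + n-BuLi), THF, −20 °C; n-BuLi (3 equiv), −20 °C; MeI, −78 °C → rt; cold 10% HCl
Reagents that add atoms: iodomethane, CI
Why: The lithium amide masks the aldehyde as an α-amino alkoxide whose chelating diamine arm, reinforced by the adjacent 5-methoxy group, should direct ortho-lithiation to the only free position next to the masked formyl group in preference to the position between the 2- and 4-methoxy groups, so that methylation and acidic hydrolysis return the ortho-methylated aldehyde (directed ortho-metalation with in situ aldehyde protection).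

Step 2
Reactants: 5 3,4,6-trimethoxy-2-methylbenzaldehyde
Product: 6 3,4,6-trimethoxy-2-methylbenzoic acid
Conditions: NaClO2, NaH2PO4, 2-methyl-2-butene, t-BuOH/H2O, rt
Reagents that add atoms: sodium chlorite, [Na+].[O-]Cl=O
Why: Pinnick (chlorite) oxidation is insensitive to the two ortho substituents, and the alkene scavenger intercepts hypochlorous acid before it can chlorinate the electron-rich ring.

Step 3
Reactants: 6 3,4,6-trimethoxy-2-methylbenzoic acid
Product: 7 methyl 3,4,6-trimethoxy-2-methylbenzoate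
Conditions: MeI, K2CO3, DMF, rt
Reagents that add atoms: iodomethane, CI
Why: Carboxylate O-alkylation (SN2 on iodomethane) esterifies the di-ortho-substituted acid without requiring attack at its shielded carbonyl carbon.

Step 4
Reactants: 8 2,4-dihydroxy-6-methylbenzaldehyde
Product: 9 2,4-bis(benzyloxy)-6-methylbenzaldehyde
Conditions: BnBr (2.5 equiv), K2CO3, DMF, 60 °C
Reagents that add atoms: benzyl bromide, BrCc1ccccc1
Why: Williamson etherification of both phenols should proceed with excess benzyl bromide on warming, the hydrogen-bonded 2-hydroxy group reacting last.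

Step 5
Reactants: 10 3-butyn-1-ol
Product: 11 tert-butyl(but-3-yn-1-yloxy)dimethylsilane
Conditions: TBSCl, imidazole, CH2Cl2, rt
Reagents that add atoms: tert-butyldimethylsilyl chloride, CC(C)(C)[Si](C)(C)Cl
Why: Standard imidazole-mediated silylation protects the primary alcohol as a TBS ether that tolerates the organolithium and amide bases used later.

Step 6
Reactants: 11 tert-butyl(but-3-yn-1-yloxy)dimethylsilane; 9 2,4-bis(benzyloxy)-6-methylbenzaldehyde
Product: 13 1-[2,4-bis(benzyloxy)-6-methylphenyl]-5-[(tert-butyldimethylsilyl)oxy]pent-2-yn-1-ol (racemic), via lithium acetylide 12 (not isolated)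
Conditions: 11, n-BuLi, THF, −78 °C; then 9, −78 → 0 °C; aq. NH4Cl
Reagents that add atoms: none
Why: 1,2-Addition of the lithium acetylide to the aldehyde forms the aryl–CH(OH)–C≡C bond, and the new carbinol centre is racemic and is erased by the oxidation that follows.

Step 7
Reactants: 13 1-[2,4-bis(benzyloxy)-6-methylphenyl]-5-[(tert-butyldimethylsilyl)oxy]pent-2-yn-1-ol
Product: 14 1-[2,4-bis(benzyloxy)-6-methylphenyl]-5-[(tert-butyldimethylsilyl)oxy]pent-2-yn-1-one
Conditions: Dess–Martin periodinane, CH2Cl2, 0 °C → rt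
Reagents that add atoms: none
Why: Dess–Martin oxidation of the benzylic propargylic alcohol should give the ynone under near-neutral conditions that leave the silyl and benzyl ethers untouched.

Step 8
Reactants: 7 methyl 3,4,6-trimethoxy-2-methylbenzoate; 14 1-[2,4-bis(benzyloxy)-6-methylphenyl]-5-[(tert-butyldimethylsilyl)oxy]pent-2-yn-1-one
Product: 17 [2,4-bis(benzyloxy)-6-methylphenyl]{7-[2-(tert-butyldimethylsilyloxy)ethyl]-5-hydroxy-1,2,4-trimethoxynaphthalen-6-yl}methanone, via lithiated toluate 15 (not isolated), via lithium allenolate 16 (not isolated)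
Conditions: 7 (1.5 equiv), LDA (1.6 equiv), THF, −78 °C; then 14, −78 → 0 °C; aq. NH4Cl
Reagents that add atoms: none
Why: In this Michael–Dieckmann (Staunton–Weinreb-type) annulation the laterally lithiated toluate adds to the alkyne β-carbon of the ynone, whose carbonyl is shielded by the 2,6-disubstituted aryl group, the allenolate then acylates at its α-carbon on the neighbouring methyl ester (C7–C8 then C5–C6 bond formation), and loss of methoxide with tautomerisation should deliver the chelated 6-aroyl-5-naphthol.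

Step 9
Reactants: 17 [2,4-bis(benzyloxy)-6-methylphenyl]{7-[2-(tert-butyldimethylsilyloxy)ethyl]-5-hydroxy-1,2,4-trimethoxynaphthalen-6-yl}methanone
Product: 18 [2,4-bis(benzyloxy)-6-methylphenyl]{7-[2-(tert-butyldimethylsilyloxy)ethyl]-1,2,4,5-tetramethoxynaphthalen-6-yl}methanone
Conditions: MeI, K2CO3, DMF, 40 °C
Reagents that add atoms: iodomethane, CI
Why: Williamson O-methylation of the only acidic group, the chelated C5 naphthol, in a polar aprotic solvent completes the 1,2,4,5-tetramethoxynaphthalene that masks the quinone.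

Step 10
Reactants: 18 [2,4-bis(benzyloxy)-6-methylphenyl]{7-[2-(tert-butyldimethylsilyloxy)ethyl]-1,2,4,5-tetramethoxynaphthalen-6-yl}methanone
Product: 19 [2,4-bis(benzyloxy)-6-methylphenyl][7-(2-hydroxyethyl)-1,2,4,5-tetramethoxynaphthalen-6-yl]methanone
Conditions: TBAF, THF, 0 °C → rt; aq. NH4Cl
Reagents that add atoms: none
Why: Fluoride-mediated desilylation frees the primary alcohol without affecting the methyl and benzyl ethers or the hindered ketone.

Step 11
Reactants: 19 [2,4-bis(benzyloxy)-6-methylphenyl][7-(2-hydroxyethyl)-1,2,4,5-tetramethoxynaphthalen-6-yl]methanone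
Product: 20 2-[6-(2,4-bis(benzyloxy)-6-methylbenzoyl)-1,2,4,5-tetramethoxynaphthalen-7-yl]acetaldehyde
Conditions: Dess–Martin periodinane, CH2Cl2, 0 °C
Reagents that add atoms: none
Why: Dess–Martin oxidation stops cleanly at the arylacetaldehyde, which is used at once because it enolises readily.

Step 12
Reactants: 20 2-[6-(2,4-bis(benzyloxy)-6-methylbenzoyl)-1,2,4,5-tetramethoxynaphthalen-7-yl]acetaldehyde
Product: 21 [2,4-bis(benzyloxy)-6-methylphenyl][1,2,4,5-tetramethoxy-7-(prop-2-yn-1-yl)naphthalen-6-yl]methanone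
Conditions: dimethyl (1-diazo-2-oxopropyl)phosphonate, K2CO3, MeOH, 0 °C
Reagents that add atoms: dimethyl (1-diazo-2-oxopropyl)phosphonate, CC(=O)C(=[N+]=[N-])P(=O)(OC)OC
Why: Ohira–Bestmann (Seyferth–Gilbert-type) homologation converts the aldehyde into the terminal alkyne through a diazoalkene and an alkylidene carbene 1,2-hydride shift, and the cold carbonate/methanol medium and short reaction time should limit isomerisation of the benzylic propargyl unit to the allene.

Step 13
Reactants: 21 [2,4-bis(benzyloxy)-6-methylphenyl][1,2,4,5-tetramethoxy-7-(prop-2-yn-1-yl)naphthalen-6-yl]methanone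
Product: 23 methyl 4-[6-(2,4-bis(benzyloxy)-6-methylbenzoyl)-1,2,4,5-tetramethoxynaphthalen-7-yl]but-2-ynoate, via lithium acetylide 22 (not isolated)
Conditions: LiHMDS (1.1 equiv), THF, −78 °C; ClCO2Me, −78 → −40 °C; aq. NH4Cl
Reagents that add atoms: methyl chloroformate, COC(=O)Cl
Why: Selective deprotonation of the sp C–H by the non-nucleophilic silylamide and C-acylation of the acetylide with methyl chloroformate gives the ynoate, while the tetra-ortho-substituted diaryl ketone is too hindered to react.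

Step 14
Reactants: 23 methyl 4-[6-(2,4-bis(benzyloxy)-6-methylbenzoyl)-1,2,4,5-tetramethoxynaphthalen-7-yl]but-2-ynoate; 24 tert-butyl acetate
Product: 26 tert-butyl 6-[6-(2,4-bis(benzyloxy)-6-methylbenzoyl)-1,2,4,5-tetramethoxynaphthalen-7-yl]-3-oxohex-4-ynoate, via lithium enolate of tert-butyl acetate 25 (not isolated)
Conditions: 24, LDA, THF, −78 °C (3 equiv of enolate); then 23, −78 °C; AcOH quench at −78 °C
Reagents that add atoms: none
Why: In this crossed Claisen condensation the lithium enolate of tert-butyl acetate adds at −78 °C to the highly electrophilic ynoate carbonyl, methoxide is lost, and the product is held as its unreactive β-keto ester enolate until the cold acidic quench, the excess enolate serving as the base for this last deprotonation.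

Step 15
Reactants: 26 tert-butyl 6-[6-(2,4-bis(benzyloxy)-6-methylbenzoyl)-1,2,4,5-tetramethoxynaphthalen-7-yl]-3-oxohex-4-ynoate
Product: 27 6-{[6-(2,4-bis(benzyloxy)-6-methylbenzoyl)-1,2,4,5-tetramethoxynaphthalen-7-yl]methyl}-4-hydroxy-2H-pyran-2-one
Conditions: (SPhos)AuNTf2 (5 mol%), MeNO2/AcOH (4:1), rt
Reagents that add atoms: none
Why: The cationic gold(I) centre coordinates the ynone triple bond and the carbonyl oxygen of the tert-butyl ester adds anti to gold at the alkyne β-carbon (C5 of the hexynoate, the future pyranone C6), so the O1–C6 bond and the lactone ring are formed in a 6-endo-dig closure. The resulting 2-tert-butoxypyrylium-type oxocarbenium ion loses isobutene irreversibly, and protodeauration of the vinylgold species by acetic acid followed by enolisation releases the 4-hydroxy-2-pyranone and the catalyst. The closest known reaction type is the gold(I)-catalysed cycloisomerisation of tert-butyl 3-oxoalk-4-ynoates to 4-hydroxy-2-pyranones. No stereocentre is formed. The step needs chemoselectivity for the ester oxygen over the oxygen of the neighbouring diaryl ketone, which could reach the same carbon by 6-exo attack: that ketone is twisted out of conjugation and flanked by four ortho substituents, its adduct has no irreversible exit and reverts, whereas isobutene loss commits the lactone pathway. Regioselectivity for the β-carbon follows from the polarisation of the ynone, and the nearly neutral medium should spare the doubly activated ArCH2 group from propargyl–allenyl isomerisation.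

Step 16
Reactants: 27 6-{[6-(2,4-bis(benzyloxy)-6-methylbenzoyl)-1,2,4,5-tetramethoxynaphthalen-7-yl]methyl}-4-hydroxy-2H-pyran-2-one
Product: 28 6-{[6-(2,4-bis(benzyloxy)-6-methylbenzoyl)-1,2,4,5-tetramethoxynaphthalen-7-yl]methyl}-2-oxo-2H-pyran-4-yl acetate
Conditions: Ac2O, pyridine, CH2Cl2, 0 °C
Reagents that add atoms: acetic anhydride, CC(=O)OC(C)=O
Why: O-Acetylation of the acidic pyranone enol with acetic anhydride and pyridine, without an acyl-transfer catalyst so that O-to-C acyl migration is avoided, masks the enolic 1,3-dicarbonyl unit that cerium(IV) would otherwise oxidise in the next step.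

Step 17
Reactants: 28 6-{[6-(2,4-bis(benzyloxy)-6-methylbenzoyl)-1,2,4,5-tetramethoxynaphthalen-7-yl]methyl}-2-oxo-2H-pyran-4-yl acetate
Product: 29 6-{[6-(2,4-bis(benzyloxy)-6-methylbenzoyl)-2,5-dimethoxy-1,4-dioxo-1,4-dihydronaphthalen-7-yl]methyl}-2-oxo-2H-pyran-4-yl acetate
Conditions: CAN (2.5 equiv), MeCN/H2O (2:1), 0 °C, short reaction time
Reagents that add atoms: water, O
Why: Oxidative demethylation with ceric ammonium nitrate takes place on the most electron-rich ring, the 1,2,4-trimethoxy-substituted one, whose radical cation is trapped by water at C1 and C4 to give the 2-methoxy-1,4-naphthoquinone, while the C5 methoxy group on the acyl-substituted ring, the benzyl ethers and the enol acetate should stay in place.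

Step 18
Reactants: 29 6-{[6-(2,4-bis(benzyloxy)-6-methylbenzoyl)-2,5-dimethoxy-1,4-dioxo-1,4-dihydronaphthalen-7-yl]methyl}-2-oxo-2H-pyran-4-yl acetate
Product: 30 6-[2,4-bis(benzyloxy)-6-methylbenzoyl]-2-hydroxy-7-[(4-hydroxy-2-oxo-2H-pyran-6-yl)methyl]-5-methoxynaphthalene-1,4-dione
Conditions: LiOH, THF/H2O (degassed), 0 °C → rt; then 1 M HCl
Reagents that add atoms: lithium hydroxide, [Li+].[OH-]
Why: Hydroxide adds at C2 of the quinone and expels methoxide (addition–elimination on a vinylogous ester) and at the same time cleaves the activated enol acetate, the pyranone and the hydroxyquinone being protected as their delocalised anions until acidification.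

Step 19
Reactants: 30 6-[2,4-bis(benzyloxy)-6-methylbenzoyl]-2-hydroxy-7-[(4-hydroxy-2-oxo-2H-pyran-6-yl)methyl]-5-methoxynaphthalene-1,4-dione
Product: 31 6-(2,4-dihydroxy-6-methylbenzoyl)-2,5-dihydroxy-7-[(4-hydroxy-2-oxo-2H-pyran-6-yl)methyl]naphthalene-1,4-dione (CNP0158797.0)
Conditions: BCl3 (excess), pentamethylbenzene, CH2Cl2, −78 → 0 °C; then H2O
Reagents that add atoms: none
Why: Boron trichloride cleaves the two aryl benzyl ethers at low temperature, pentamethylbenzene trapping the benzyl cations by Friedel–Crafts alkylation, and on warming removes the C5 methyl ether selectively through the boron chelate with the peri C4 quinone carbonyl and the C6 ketone (Lewis acid ether cleavage).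

**Compound list**

1 | 2,4,5-trimethoxybenzaldehyde | COc1cc(OC)c(C=O)cc1OC | starting material
2 | lithium [(2-(dimethylamino)ethyl)(methyl)amino](2,4,5-trimethoxyphenyl)methanolate (racemic, not isolated) | CN(C)CCN(C)C(O[Li])c1cc(OC)c(OC)cc1OC | intermediate
3 | lithium [(2-(dimethylamino)ethyl)(methyl)amino](2-lithio-3,4,6-trimethoxyphenyl)methanolate (racemic, not isolated) | CN(C)CCN(C)C(O[Li])c1c([Li])c(OC)c(OC)cc1OC | intermediate
4 | lithium [(2-(dimethylamino)ethyl)(methyl)amino](3,4,6-trimethoxy-2-methylphenyl)methanolate (racemic, not isolated) | CN(C)CCN(C)C(O[Li])c1c(C)c(OC)c(OC)cc1OC | intermediate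
5 | 3,4,6-trimethoxy-2-methylbenzaldehyde | Cc1c(C=O)c(OC)cc(OC)c1OC | intermediate
6 | 3,4,6-trimethoxy-2-methylbenzoic acid | Cc1c(C(=O)O)c(OC)cc(OC)c1OC | intermediate
7 | methyl 3,4,6-trimethoxy-2-methylbenzoate | COC(=O)c1c(C)c(OC)c(OC)cc1OC | intermediate
8 | 2,4-dihydroxy-6-methylbenzaldehyde | Cc1cc(O)cc(O)c1C=O | starting material
9 | 2,4-bis(benzyloxy)-6-methylbenzaldehyde | Cc1cc(OCc2ccccc2)cc(OCc2ccccc2)c1C=O | intermediate
10 | 3-butyn-1-ol | C#CCCO | starting material
11 | tert-butyl(but-3-yn-1-yloxy)dimethylsilane | C#CCCO[Si](C)(C)C(C)(C)C | intermediate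
12 | lithium acetylide of 11 (not isolated) | [Li]C#CCCO[Si](C)(C)C(C)(C)C | intermediate
13 | 1-[2,4-bis(benzyloxy)-6-methylphenyl]-5-[(tert-butyldimethylsilyl)oxy]pent-2-yn-1-ol (racemic) | Cc1cc(OCc2ccccc2)cc(OCc2ccccc2)c1C(O)C#CCCO[Si](C)(C)C(C)(C)C | intermediate
14 | 1-[2,4-bis(benzyloxy)-6-methylphenyl]-5-[(tert-butyldimethylsilyl)oxy]pent-2-yn-1-one | Cc1cc(OCc2ccccc2)cc(OCc2ccccc2)c1C(=O)C#CCCO[Si](C)(C)C(C)(C)C | intermediate
15 | methyl 2-(lithiomethyl)-3,4,6-trimethoxybenzoate (not isolated) | [Li]Cc1c(C(=O)OC)c(OC)cc(OC)c1OC | intermediate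
16 | lithium allenolate from conjugate addition of 15 to 14 (racemic, not isolated) | [Li]OC(=C=C(CCO[Si](C)(C)C(C)(C)C)Cc1c(C(=O)OC)c(OC)cc(OC)c1OC)c1c(C)cc(OCc2ccccc2)cc1OCc1ccccc1 | intermediate
17 | [2,4-bis(benzyloxy)-6-methylphenyl]{7-[2-(tert-butyldimethylsilyloxy)ethyl]-5-hydroxy-1,2,4-trimethoxynaphthalen-6-yl}methanone | Cc1cc(OCc2ccccc2)cc(OCc2ccccc2)c1C(=O)c1c(CCO[Si](C)(C)C(C)(C)C)cc2c(OC)c(OC)cc(OC)c2c1O | intermediate
18 | [2,4-bis(benzyloxy)-6-methylphenyl]{7-[2-(tert-butyldimethylsilyloxy)ethyl]-1,2,4,5-tetramethoxynaphthalen-6-yl}methanone | Cc1cc(OCc2ccccc2)cc(OCc2ccccc2)c1C(=O)c1c(CCO[Si](C)(C)C(C)(C)C)cc2c(OC)c(OC)cc(OC)c2c1OC | intermediate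
19 | [2,4-bis(benzyloxy)-6-methylphenyl][7-(2-hydroxyethyl)-1,2,4,5-tetramethoxynaphthalen-6-yl]methanone | Cc1cc(OCc2ccccc2)cc(OCc2ccccc2)c1C(=O)c1c(CCO)cc2c(OC)c(OC)cc(OC)c2c1OC | intermediate
20 | 2-[6-(2,4-bis(benzyloxy)-6-methylbenzoyl)-1,2,4,5-tetramethoxynaphthalen-7-yl]acetaldehyde | Cc1cc(OCc2ccccc2)cc(OCc2ccccc2)c1C(=O)c1c(CC=O)cc2c(OC)c(OC)cc(OC)c2c1OC | intermediate
21 | [2,4-bis(benzyloxy)-6-methylphenyl][1,2,4,5-tetramethoxy-7-(prop-2-yn-1-yl)naphthalen-6-yl]methanone | Cc1cc(OCc2ccccc2)cc(OCc2ccccc2)c1C(=O)c1c(CC#C)cc2c(OC)c(OC)cc(OC)c2c1OC | intermediate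
22 | lithium acetylide of 21 (not isolated) | Cc1cc(OCc2ccccc2)cc(OCc2ccccc2)c1C(=O)c1c(CC#C[Li])cc2c(OC)c(OC)cc(OC)c2c1OC | intermediate
23 | methyl 4-[6-(2,4-bis(benzyloxy)-6-methylbenzoyl)-1,2,4,5-tetramethoxynaphthalen-7-yl]but-2-ynoate | Cc1cc(OCc2ccccc2)cc(OCc2ccccc2)c1C(=O)c1c(CC#CC(=O)OC)cc2c(OC)c(OC)cc(OC)c2c1OC | intermediate
24 | tert-butyl acetate | CC(=O)OC(C)(C)C | starting material
25 | lithium enolate of tert-butyl acetate (not isolated) | [Li]OC(=C)OC(C)(C)C | intermediate
26 | tert-butyl 6-[6-(2,4-bis(benzyloxy)-6-methylbenzoyl)-1,2,4,5-tetramethoxynaphthalen-7-yl]-3-oxohex-4-ynoate | CC(C)(C)OC(=O)CC(=O)C#CCc1cc2c(OC)c(OC)cc(OC)c2c(OC)c1C(=O)c1c(C)cc(OCc2ccccc2)cc1OCc1ccccc1 | intermediate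
27 | 6-{[6-(2,4-bis(benzyloxy)-6-methylbenzoyl)-1,2,4,5-tetramethoxynaphthalen-7-yl]methyl}-4-hydroxy-2H-pyran-2-one | O=c1cc(O)cc(Cc2cc3c(OC)c(OC)cc(OC)c3c(OC)c2C(=O)c2c(C)cc(OCc3ccccc3)cc2OCc2ccccc2)o1 | intermediate
28 | 6-{[6-(2,4-bis(benzyloxy)-6-methylbenzoyl)-1,2,4,5-tetramethoxynaphthalen-7-yl]methyl}-2-oxo-2H-pyran-4-yl acetate | CC(=O)Oc1cc(Cc2cc3c(OC)c(OC)cc(OC)c3c(OC)c2C(=O)c2c(C)cc(OCc3ccccc3)cc2OCc2ccccc2)oc(=O)c1 | intermediate
29 | 6-{[6-(2,4-bis(benzyloxy)-6-methylbenzoyl)-2,5-dimethoxy-1,4-dioxo-1,4-dihydronaphthalen-7-yl]methyl}-2-oxo-2H-pyran-4-yl acetate | CC(=O)Oc1cc(Cc2cc3c(c(OC)c2C(=O)c2c(C)cc(OCc4ccccc4)cc2OCc2ccccc2)C(=O)C=C(OC)C3=O)oc(=O)c1 | intermediate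
30 | 6-[2,4-bis(benzyloxy)-6-methylbenzoyl]-2-hydroxy-7-[(4-hydroxy-2-oxo-2H-pyran-6-yl)methyl]-5-methoxynaphthalene-1,4-dione | O=c1cc(O)cc(Cc2cc3c(c(OC)c2C(=O)c2c(C)cc(OCc4ccccc4)cc2OCc2ccccc2)C(=O)C=C(O)C3=O)o1 | intermediate
31 | 6-(2,4-dihydroxy-6-methylbenzoyl)-2,5-dihydroxy-7-[(4-hydroxy-2-oxo-2H-pyran-6-yl)methyl]naphthalene-1,4-dione (CNP0158797.0) | Cc1cc(O)cc(O)c1C(=O)c1c(Cc2cc(O)cc(=O)o2)cc2c(c1O)C(=O)C=C(O)C2=O | target

**Summary**

Total step count: 19.
Longest linear sequence: 15 steps (steps 1–3 and 8–19; the ynone branch through step 4 or 5, then 6, 7 and 8–19, is equally long).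

Steps most likely to fail:

1. Step 8 (annulation). The lithiated toluate may remove a propargylic proton from the ynone (quenching the nucleophile and isomerising the ynone to an allenone) faster than it adds in conjugate fashion, or the allenolate may fail to close onto the hindered ester. The fallback sets out from ynone 14 and replaces the alkyne acceptor by a vinylogous ester. Conjugate addition of methanol to 14 (MeOH, catalytic DABCO, rt) should give 1-[2,4-bis(benzyloxy)-6-methylphenyl]-5-[(tert-butyldimethylsilyl)oxy]-3-methoxypent-2-en-1-one F1 as an E/Z mixture. Lithiated toluate 15 (from 7, LDA, THF, −78 °C) is then condensed with F1 in the classical Staunton–Weinreb manner: conjugate addition, Dieckmann acylation of the enolate on the methyl ester, and β-elimination of methanol on warming. This comes back to the route at naphthol 17.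

2. Step 14 (Claisen condensation). The ester enolate may deprotonate the doubly activated ArCH2 group of the ynoate, leading to propargyl–allenyl isomerisation, or may add in conjugate fashion instead of attacking the ester carbonyl. The fallback sets out from alkyne 21 and introduces the carbonyl carbon at the aldehyde oxidation level. Acetylide 22 (from 21, LiHMDS, THF, −78 °C) is formylated with DMF and quenched into aqueous KH2PO4 to give 4-[6-(2,4-bis(benzyloxy)-6-methylbenzoyl)-1,2,4,5-tetramethoxynaphthalen-7-yl]but-2-ynal F2. The much more electrophilic aldehyde should take up lithium enolate 25 at −78 °C by fast 1,2-addition to give racemic tert-butyl 6-[6-(2,4-bis(benzyloxy)-6-methylbenzoyl)-1,2,4,5-tetramethoxynaphthalen-7-yl]-3-hydroxyhex-4-ynoate F3. Dess–Martin oxidation of F3 then comes back to the route at β-keto ester 26.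

3. Step 15 (gold cyclisation). The gold-activated alkyne may be captured by the oxygen of the neighbouring diaryl ketone (6-exo attack), or the tert-butyl group may be lost under acid or gold before ring closure, followed by decarboxylation of the β-keto acid. The fallback sets out from aldehyde 20 and assembles the pyranone by classical acyl-acetoacetate condensation without a π-acid.
   - Pinnick oxidation of 20 gives 2-[6-(2,4-bis(benzyloxy)-6-methylbenzoyl)-1,2,4,5-tetramethoxynaphthalen-7-yl]acetic acid F4.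
   - Carbonyldiimidazole converts F4 into 2-[6-(2,4-bis(benzyloxy)-6-methylbenzoyl)-1,2,4,5-tetramethoxynaphthalen-7-yl]-1-(1H-imidazol-1-yl)ethan-1-one F5.
   - C-Acylation of the dianion of methyl acetoacetate (NaH, then n-BuLi, THF, −78 °C) with F5 gives methyl 6-[6-(2,4-bis(benzyloxy)-6-methylbenzoyl)-1,2,4,5-tetramethoxynaphthalen-7-yl]-3,5-dioxohexanoate F6.
   - DBU in toluene lactonises F6 through its C5 enol oxygen with loss of methanol, which comes back to the route at pyranone 27.
   - The tetra-ortho-substituted diaryl ketone should be too hindered for the competing aldol closure of the triketide chain.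

**Further compounds**

F1 | step 8 | 1-[2,4-bis(benzyloxy)-6-methylphenyl]-5-[(tert-butyldimethylsilyl)oxy]-3-methoxypent-2-en-1-one (E/Z mixture) | Cc1cc(OCc2ccccc2)cc(OCc2ccccc2)c1C(=O)C=C(OC)CCO[Si](C)(C)C(C)(C)C
F2 | step 14 | 4-[6-(2,4-bis(benzyloxy)-6-methylbenzoyl)-1,2,4,5-tetramethoxynaphthalen-7-yl]but-2-ynal | Cc1cc(OCc2ccccc2)cc(OCc2ccccc2)c1C(=O)c1c(CC#CC=O)cc2c(OC)c(OC)cc(OC)c2c1OC
F3 | step 14 | tert-butyl 6-[6-(2,4-bis(benzyloxy)-6-methylbenzoyl)-1,2,4,5-tetramethoxynaphthalen-7-yl]-3-hydroxyhex-4-ynoate (racemic) | CC(C)(C)OC(=O)CC(O)C#CCc1cc2c(OC)c(OC)cc(OC)c2c(OC)c1C(=O)c1c(C)cc(OCc2ccccc2)cc1OCc1ccccc1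
F4 | step 15 | 2-[6-(2,4-bis(benzyloxy)-6-methylbenzoyl)-1,2,4,5-tetramethoxynaphthalen-7-yl]acetic acid | Cc1cc(OCc2ccccc2)cc(OCc2ccccc2)c1C(=O)c1c(CC(=O)O)cc2c(OC)c(OC)cc(OC)c2c1OC
F5 | step 15 | 2-[6-(2,4-bis(benzyloxy)-6-methylbenzoyl)-1,2,4,5-tetramethoxynaphthalen-7-yl]-1-(1H-imidazol-1-yl)ethan-1-one | Cc1cc(OCc2ccccc2)cc(OCc2ccccc2)c1C(=O)c1c(CC(=O)n3ccnc3)cc2c(OC)c(OC)cc(OC)c2c1OC
F6 | step 15 | methyl 6-[6-(2,4-bis(benzyloxy)-6-methylbenzoyl)-1,2,4,5-tetramethoxynaphthalen-7-yl]-3,5-dioxohexanoate | COC(=O)CC(=O)CC(=O)Cc1cc2c(OC)c(OC)cc(OC)c2c(OC)c1C(=O)c1c(C)cc(OCc2ccccc2)cc1OCc1ccccc1
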